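**Retrosynthetic overview**

- The strategy rests on ring B: the oxygens at C2' and C5' stand para to each other and flank the C3'-OH/C4'-OMe pair. Ring B is therefore the reduced, doubly methylated form of a 2',5'-p-quinone, and that quinone traces back to a 3',4',5'-trioxygenated ring made from symmetric methyl 4-O-methylgallate.
- Key disconnection: the C2'–O bond, made by para-oxidation of the single free phenol (5'-OH) of 5,3'-dibenzyloxy-5'-hydroxy-7,4'-dimethoxyflavone with ON(SO3K)2. Reduction, double O-methylation and hydrogenolysis of the two benzyl ethers then give the target.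
- The benzyl ether placed during monobenzylation of the gallate marks the later 3'-OH. The second gallate hydroxyl travels as a MOM ether and is the phenol that is oxidised.
- Flavone assembly: Steglich ester from the ring B acid and monobenzylated 2,6-dihydroxy-4-methoxyacetophenone, Baker–Venkataraman shift, then acid cyclodehydration.
- Ring order: rings A and B are bought as aromatic building blocks. Ring C (the pyranone) is the only ring formed, in step 7. The key step closes no ring.

Key step: step 8

Remark: flavone locants are used throughout (ring A = benzo ring C5–C8, ring C = pyranone, ring B = 2-aryl ring with primed locants); the 1,3-diketone is drawn as its diketo tautomer although it should exist largely as the chelated enol.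

**Route**

Step 1
Reactants: 1 methyl 3,5-dihydroxy-4-methoxybenzoate; 2 benzyl bromide
Product: 3 methyl 3-benzyloxy-5-hydroxy-4-methoxybenzoate
Conditions: BnBr (1.0 equiv), K2CO3, DMF, rt; chromatography, recovered 1 recycled
Reagents that add atoms: benzyl bromide (2), BrCc1ccccc1
Why: Williamson ether synthesis on a diphenol whose two hydroxyls are equivalent by symmetry, so either one gives the same monoether, and limiting the bromide should keep dibenzylation down.

Step 2
Reactants: 3 methyl 3-benzyloxy-5-hydroxy-4-methoxybenzoate
Product: 4 methyl 3-benzyloxy-4-methoxy-5-(methoxymethoxy)benzoate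
Conditions: MOMCl, K2CO3, acetone, 0 °C to rt
Reagents that add atoms: chloromethyl methyl ether (MOMCl), COCCl
Why: O-alkylation of the remaining phenoxide with the reactive alpha-chloro ether (Williamson-type acetal formation) should give a MOM ether that withstands the basic steps ahead and falls off under mild acid.

Step 3
Reactants: 4 methyl 3-benzyloxy-4-methoxy-5-(methoxymethoxy)benzoate
Product: 5 3-benzyloxy-4-methoxy-5-(methoxymethoxy)benzoic acid
Conditions: NaOH (aq), THF–MeOH, 45 °C; then cold 1 M HCl to pH 4
Reagents that add atoms: sodium hydroxide, [Na+].[OH-]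
Why: Saponification of the methyl ester (acyl–oxygen cleavage by hydroxide) leaves the benzyl and MOM ethers alone, and the brief cold acidification to pH 4 is too mild to open the acetal.

Step 4
Reactants: 6 2,6-dihydroxy-4-methoxyacetophenone; 2 benzyl bromide
Product: 7 2-benzyloxy-6-hydroxy-4-methoxyacetophenone
Conditions: BnBr (1.05 equiv), K2CO3, acetone, reflux
Reagents that add atoms: benzyl bromide (2), BrCc1ccccc1
Why: Williamson etherification should stop cleanly at the monoether, because after the first alkylation the remaining hydroxyl is locked in a hydrogen bond to the acetyl carbonyl and is far less nucleophilic.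

Step 5
Reactants: 5 3-benzyloxy-4-methoxy-5-(methoxymethoxy)benzoic acid; 7 2-benzyloxy-6-hydroxy-4-methoxyacetophenone
Product: 8 2-acetyl-3-benzyloxy-5-methoxyphenyl 3-benzyloxy-4-methoxy-5-(methoxymethoxy)benzoate
Conditions: DCC, DMAP, CH2Cl2, rt
Reagents that add atoms: none
Why: Steglich esterification, in which the acylpyridinium ion formed from the O-acylisourea is reactive enough to acylate the hindered, hydrogen-bonded phenol under neutral conditions that spare the MOM acetal.

Step 6
Reactants: 8 2-acetyl-3-benzyloxy-5-methoxyphenyl 3-benzyloxy-4-methoxy-5-(methoxymethoxy)benzoate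
Product: 9 1-(2-benzyloxy-6-hydroxy-4-methoxyphenyl)-3-[3-benzyloxy-4-methoxy-5-(methoxymethoxy)phenyl]propane-1,3-dione
Conditions: KOH (powdered), pyridine, 50 °C; then cold dilute AcOH
Reagents that add atoms: none
Why: Baker–Venkataraman rearrangement, in which the methyl ketone enolate attacks the neighbouring aryl ester intramolecularly and the O-to-C acyl shift is driven by formation of the phenoxide and the stabilised beta-diketonate.

Step 7
Reactants: 9 1-(2-benzyloxy-6-hydroxy-4-methoxyphenyl)-3-[3-benzyloxy-4-methoxy-5-(methoxymethoxy)phenyl]propane-1,3-dione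
Product: 11 5-benzyloxy-2-(3-benzyloxy-5-hydroxy-4-methoxyphenyl)-7-methoxychromen-4-one, via MOM-protected flavone 10 (not isolated)
Conditions: HCl (1 M in MeOH), THF, 45 °C
Reagents that add atoms: none
Why: Acid-catalysed cyclodehydration (the phenol adds to the activated beta-carbonyl to give a 2-hydroxychromanone hemiketal that dehydrates) closes ring C, and acetal exchange with methanol in the same medium removes the MOM group, while HCl in methanol is much weaker than the HCl–AcOH mixtures needed to cleave a 5-O-benzyl ether.

Step 8
Reactants: 11 5-benzyloxy-2-(3-benzyloxy-5-hydroxy-4-methoxyphenyl)-7-methoxychromen-4-one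
Product: 12 5-benzyloxy-2-(5-benzyloxy-4-methoxy-3,6-dioxocyclohexa-1,4-dien-1-yl)-7-methoxychromen-4-one
Conditions: ON(SO3K)2 (3 equiv), aq. KH2PO4 (pH 6), methyltrioctylammonium chloride (cat.), CH2Cl2–H2O, rt
Reagents that add atoms: potassium nitrosodisulfonate, [K+].[K+].[O]N(S(=O)(=O)[O-])S(=O)(=O)[O-]
Why: Teuber oxidation: one equivalent of the nitroxyl radical ON(SO3K)2 removes the hydrogen of the 5'-OH, the only free phenol in 11, a second equivalent recombines through its oxygen with the phenoxyl radical at the para carbon C2', and the resulting 4-aminoxycyclohexa-2,5-dienone loses HN(SO3K)2 to leave the C2' carbonyl. The closest known reaction type is the oxidation of para-unsubstituted 2,3-dialkoxyphenols and 3,5-disubstituted phenols to p-benzoquinones with this reagent. The step forms only the C2'–O bond, so no ring is closed and no stereocentre arises. The selectivity needed is para attack (C2') over ortho attack (C6', or ipso at C4'), and it should be secured by the high para spin density of the phenoxyl radical, the para preference of this oxidant whenever the para carbon carries hydrogen, and the methoxy group that blocks C4'. Ring A cannot compete because its 5-OH is benzylated, the chromone enone offers no phenolic hydrogen, and the phosphate buffer keeps hydroxide from displacing the vinylogous-ester alkoxy groups of quinone 12.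

Step 9
Reactants: 12 5-benzyloxy-2-(5-benzyloxy-4-methoxy-3,6-dioxocyclohexa-1,4-dien-1-yl)-7-methoxychromen-4-one
Product: 13 5-benzyloxy-2-(3-benzyloxy-2,5-dihydroxy-4-methoxyphenyl)-7-methoxychromen-4-one
Conditions: Na2S2O4, EtOAc–H2O, rt, under Ar; crude product used at once
Reagents that add atoms: none
Why: Two-electron reduction of the p-benzoquinone to the hydroquinone by dithionite is fast at room temperature and does not touch the chromone or the benzyl ethers.

Step 10
Reactants: 13 5-benzyloxy-2-(3-benzyloxy-2,5-dihydroxy-4-methoxyphenyl)-7-methoxychromen-4-one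
Product: 14 5-benzyloxy-2-(3-benzyloxy-2,4,5-trimethoxyphenyl)-7-methoxychromen-4-one
Conditions: Me2SO4 (excess), K2CO3, degassed acetone, reflux, under Ar
Reagents that add atoms: dimethyl sulfate, COS(=O)(=O)OC
Why: Williamson O-methylation of both new phenols, where excess reagent can be used to drive the flanked 2'-OH because the 5-OH and 3'-OH are masked as benzyl ethers and no other hydroxyl is present.

Step 11
Reactants: 14 5-benzyloxy-2-(3-benzyloxy-2,4,5-trimethoxyphenyl)-7-methoxychromen-4-one
Product: 15 5,3'-dihydroxy-7,2',4',5'-tetramethoxyflavone (5-hydroxy-2-(3-hydroxy-2,4,5-trimethoxyphenyl)-7-methoxychromen-4-one)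
Conditions: H2 (1 atm), Pd/C, EtOAc–MeOH, rt
Reagents that add atoms: none
Why: Catalytic hydrogenolysis cleaves both benzyl aryl ethers and should leave the methyl ethers and the conjugated C2=C3 bond of the chromone intact at one atmosphere, freeing the 5-OH and 3'-OH.

**Compound list**

1 | methyl 3,5-dihydroxy-4-methoxybenzoate | COC(=O)c1cc(O)c(OC)c(O)c1 | starting material
2 | benzyl bromide | BrCc1ccccc1 | starting material
3 | methyl 3-benzyloxy-5-hydroxy-4-methoxybenzoate | COC(=O)c1cc(O)c(OC)c(OCc2ccccc2)c1 | intermediate
4 | methyl 3-benzyloxy-4-methoxy-5-(methoxymethoxy)benzoate | COCOc1cc(cc(OCc2ccccc2)c1OC)C(=O)OC | intermediate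
5 | 3-benzyloxy-4-methoxy-5-(methoxymethoxy)benzoic acid | COCOc1cc(cc(OCc2ccccc2)c1OC)C(=O)O | intermediate
6 | 2,6-dihydroxy-4-methoxyacetophenone | CC(=O)c1c(O)cc(OC)cc1O | starting material
7 | 2-benzyloxy-6-hydroxy-4-methoxyacetophenone | CC(=O)c1c(O)cc(OC)cc1OCc1ccccc1 | intermediate
8 | 2-acetyl-3-benzyloxy-5-methoxyphenyl 3-benzyloxy-4-methoxy-5-(methoxymethoxy)benzoate | CC(=O)c1c(OCc2ccccc2)cc(OC)cc1OC(=O)c1cc(OCc2ccccc2)c(OC)c(OCOC)c1 | intermediate
9 | 1-(2-benzyloxy-6-hydroxy-4-methoxyphenyl)-3-[3-benzyloxy-4-methoxy-5-(methoxymethoxy)phenyl]propane-1,3-dione | COCOc1cc(cc(OCc2ccccc2)c1OC)C(=O)CC(=O)c1c(O)cc(OC)cc1OCc1ccccc1 | intermediate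
10 | 5-benzyloxy-2-[3-benzyloxy-4-methoxy-5-(methoxymethoxy)phenyl]-7-methoxychromen-4-one (MOM-protected flavone) | COCOc1cc(cc(OCc2ccccc2)c1OC)-c1cc(=O)c2c(OCc3ccccc3)cc(OC)cc2o1 | intermediate
11 | 5-benzyloxy-2-(3-benzyloxy-5-hydroxy-4-methoxyphenyl)-7-methoxychromen-4-one (5,3'-dibenzyloxy-5'-hydroxy-7,4'-dimethoxyflavone) | COc1cc(OCc2ccccc2)c2c(=O)cc(-c3cc(O)c(OC)c(OCc4ccccc4)c3)oc2c1 | intermediate
12 | 5-benzyloxy-2-(5-benzyloxy-4-methoxy-3,6-dioxocyclohexa-1,4-dien-1-yl)-7-methoxychromen-4-one (ring B 2',5'-quinone) | COc1cc(OCc2ccccc2)c2c(=O)cc(C3=CC(=O)C(OC)=C(OCc4ccccc4)C3=O)oc2c1 | intermediate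
13 | 5-benzyloxy-2-(3-benzyloxy-2,5-dihydroxy-4-methoxyphenyl)-7-methoxychromen-4-one | COc1cc(OCc2ccccc2)c2c(=O)cc(-c3cc(O)c(OC)c(OCc4ccccc4)c3O)oc2c1 | intermediate
14 | 5-benzyloxy-2-(3-benzyloxy-2,4,5-trimethoxyphenyl)-7-methoxychromen-4-one | COc1cc(OCc2ccccc2)c2c(=O)cc(-c3cc(OC)c(OC)c(OCc4ccccc4)c3OC)oc2c1 | intermediate
15 | 5,3'-dihydroxy-7,2',4',5'-tetramethoxyflavone | COc1cc(O)c2c(=O)cc(-c3cc(OC)c(OC)c(O)c3OC)oc2c1 | target

**Step count**

Total steps: 11. Longest linear sequence: 10 steps (from 1 through steps 1–3 and 5–11 to 15); the ring A branch (step 4) joins at step 5.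

**Steps most likely to fail, with fallbacks**

1. Step 8 (key step). Radical coupling may occur at the ortho carbon C6', or at C4' with loss of methanol, instead of at the crowded C2'. The poorly soluble flavone may also convert slowly, and water may add to the quinone over a long reaction time. The fallback sets out from 11 and installs the C2' oxygen by an ionic route, the Elbs persulfate oxidation. K2S2O8 in cold aqueous KOH–pyridine should let the phenoxide of 11 attack the peroxide oxygen through its para carbon only. This gives potassium 6-benzyloxy-2-(5-benzyloxy-7-methoxy-4-oxochromen-2-yl)-4-hydroxy-5-methoxyphenyl sulfate F1. Hydrolysis of the sulfate monoester with dilute HCl in THF at about 40 °C should give the hydroquinone directly. The fallback rejoins the route at 13, bypassing quinone 12 and step 9.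

2. Step 7. The 5-O-benzyl ether, activated by the neighbouring C4 carbonyl, may be lost by acidolysis during ring closure, or the acetal may cleave incompletely if the acid is kept weak enough to prevent this. The fallback sets out from 9 and separates ring closure from unmasking. NaOAc-buffered AcOH at 100 °C closes ring C without a strong acid and should give the MOM-protected flavone 10, now isolated. The acetal is then removed without a proton acid by ZnBr2 and n-PrSH in CH2Cl2 at 0 °C, which transfers the methoxymethyl group to the thiol. The fallback rejoins the route at 11.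

3. Step 10. The electron-rich hydroquinone may be reoxidised by air to the quinone under basic conditions before both hydroxyls are capped, and the 2'-OH, flanked on both sides, may methylate slowly. The fallback sets out from 12 and traps the reduced ring as it forms. Reductive acetylation with Zn dust, Ac2O and NaOAc at room temperature should give the air-stable 5-benzyloxy-2-(2,5-diacetoxy-3-benzyloxy-4-methoxyphenyl)-7-methoxychromen-4-one F2. Treatment with Me2SO4 and K2CO3 in MeOH–acetone at reflux then removes the acetates by methanolysis and methylates each phenoxide as it is released. The fallback rejoins the route at 14, bypassing 13.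

**Further compounds**

F1 | step 8 | potassium 6-benzyloxy-2-(5-benzyloxy-7-methoxy-4-oxochromen-2-yl)-4-hydroxy-5-methoxyphenyl sulfate | [K+].COc1cc(OCc2ccccc2)c2c(=O)cc(-c3cc(O)c(OC)c(OCc4ccccc4)c3OS(=O)(=O)[O-])oc2c1
F0 | step 7 | none | none
F2 | step 10 | 5-benzyloxy-2-(2,5-diacetoxy-3-benzyloxy-4-methoxyphenyl)-7-methoxychromen-4-one | COc1cc(OCc2ccccc2)c2c(=O)cc(-c3cc(OC(C)=O)c(OC)c(OCc4ccccc4)c3OC(C)=O)oc2c1
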